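**Retrosynthetic overview**
1. The target comes from an O-benzyl tricos-2-enyl arene. One final hydrogenation saturates the chain and frees the phenol.
2. That alkene comes from an (E)-1-aryltricos-1-en-3-one. The C3 oxygen is removed by reductive 1,3-transposition of the tosylhydrazone.
3. Key disconnection is C1=C2 of the chain: a crossed aldol (Claisen–Schmidt) condensation of 2-(benzyloxy)-3,5-dimethoxybenzaldehyde (fragment A, ring + C1) with docosan-2-one (fragment B, C2–C23).
4. Fragment A comes from 2,4-dimethoxybenzaldehyde (Baeyer–Villiger, ortho-formylation, benzylation). Fragment B comes from 1-bromoicosane and N-methoxy-N-methylacetamide.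
5. Rings: the single benzene ring is bought, and no ring is formed.

Assumption: the target (2,4-dimethoxy-6-tricosylphenol, side chain counted as 23 carbons) has no stereocentre and no stereogenic double bond, so it is achiral and there is no enantiomer to select.

**Step 1**
Reactants: 1 2,4-dimethoxybenzaldehyde
Product: 3 2,4-dimethoxyphenol, via 2,4-dimethoxyphenyl formate 2 (not isolated)
Conditions: mCPBA (1.3 equiv), CH2Cl2, 0 °C → rt; aq. Na2SO3/NaHCO3 wash; then K2CO3 (0.1 equiv), MeOH, rt
Reagents that add atoms: mCPBA, O=C(OO)c1cccc(Cl)c1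
Why: In this Baeyer–Villiger (Dakin-type) oxidation the electron-rich aryl group migrates in preference to hydride, and the very labile aryl formate is then cleaved by base-catalysed methanolysis; no stereocentre is involved.

**Step 2**
Reactants: 3 2,4-dimethoxyphenol
Product: 5 2-hydroxy-3,5-dimethoxybenzaldehyde, via 2-(hydroxymethyl)-4,6-dimethoxyphenol 4 (not isolated)
Conditions: MgCl2 (anhydrous, 2 equiv), Et3N (3.75 equiv), (CH2O)n (7 equiv), MeCN, reflux; 1 M HCl work-up
Reagents that add atoms: paraformaldehyde (reacts as formaldehyde), C=O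
Why: In the Casnati–Skattebøl ortho-formylation the magnesium phenoxide delivers coordinated formaldehyde only to the carbon ortho to oxygen (here the single free C6, whereas ordinary electrophilic formylation would attack C5), and a second formaldehyde oxidises the benzylic alkoxide of 4 by Oppenauer-type hydride transfer.

**Step 3**
Reactants: 5 2-hydroxy-3,5-dimethoxybenzaldehyde
Product: 6 2-(benzyloxy)-3,5-dimethoxybenzaldehyde
Conditions: BnBr (1.2 equiv), K2CO3 (2 equiv), DMF, 60 °C
Reagents that add atoms: benzyl bromide, BrCc1ccccc1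
Why: Williamson ether synthesis on the phenoxide masks the acidic ortho-OH, which would otherwise deactivate the aldehyde in base and later close chroman-type hemiketals on the C3 ketone, with a group that the final hydrogenation removes.

**Step 4**
Reactants: 7 1-bromoicosane; 8 N-methoxy-N-methylacetamide
Product: 11 docosan-2-one, via icosylmagnesium bromide 9 (not isolated), via tetrahedral magnesium adduct 10 (not isolated)
Conditions: Mg turnings (1.2 equiv), I2 (crystal), THF, 45–50 °C; then 8 (1.2 equiv), THF, 0 °C → rt; 1 M HCl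
Reagents that add atoms: none
Why: In the Weinreb ketone synthesis the Grignard reagent adds once to give the chelated adduct 10, which survives until the acidic quench, so no tertiary alcohol can form.

**Step 5 (key step)**
Reactants: 6 2-(benzyloxy)-3,5-dimethoxybenzaldehyde (1.1 equiv); 11 docosan-2-one
Product: 13 (E)-1-[2-(benzyloxy)-3,5-dimethoxyphenyl]tricos-1-en-3-one, via racemic aldol adduct 12 (not isolated)
Conditions: KOH (1 equiv), EtOH/THF 1:1, 50 °C, 24 h
Reagents that add atoms: none
Why: In this Claisen–Schmidt crossed aldol condensation the aldehyde cannot enolise, aldol addition is reversible, and only the methyl-side adduct 12 dehydrates readily (E1cB), so the linear aryl-conjugated E-enone accumulates and the racemic carbinol centre of 12 is erased.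

**Step 6**
Reactants: 13 (E)-1-[2-(benzyloxy)-3,5-dimethoxyphenyl]tricos-1-en-3-one
Product: 14 tosylhydrazone of 13 (C=C still E, C=N a syn/anti mixture)
Conditions: TsNHNH2 (1.15 equiv), EtOH/THF 2:1, 50 °C, no added acid; crystallise on cooling
Reagents that add atoms: 4-methylbenzenesulfonohydrazide, Cc1ccc(cc1)S(=O)(=O)NN
Why: Hydrazone condensation at the unhindered ketone is fast, and working at mild temperature without acid or base suppresses aza-Michael closure to a pyrazoline.

**Step 7**
Reactants: 14 tosylhydrazone of 13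
Product: 17 2-(benzyloxy)-1,5-dimethoxy-3-[(2E)-tricos-2-en-1-yl]benzene, via N-boryl tosylhydrazine 15 (not isolated), via allylic diazene 16 (not isolated)
Conditions: catecholborane (1.5 equiv), CHCl3, −10 → 0 °C, 2 h; then NaOAc·3H2O (3 equiv), reflux, 1 h; chromatography
Reagents that add atoms: none
Why: In this Kabalka-type reductive transposition of an enone tosylhydrazone, B–H adds across C=N, acetate triggers loss of sulfinate to give diazene 16, and a concerted retro-ene loss of N2 puts hydrogen on C1 and moves the alkene to C2=C3, so the transient racemic C3 centre disappears and the alkene geometry does not matter for the next step.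

**Step 8**
Reactants: 17 2-(benzyloxy)-1,5-dimethoxy-3-[(2E)-tricos-2-en-1-yl]benzene
Product: 18 2,4-dimethoxy-6-tricosylphenol (target)
Conditions: H2 (1 atm), 10% Pd/C, THF/EtOH 1:1, 40 °C; filter under N2; recrystallise
Reagents that add atoms: none
Why: Catalytic hydrogenation saturates the isolated disubstituted alkene and hydrogenolyses the aryl benzyl ether in one operation while the aryl methyl ethers and the arene are inert, so the oxidation-prone phenol appears only at the very end and no stereocentre is created.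

**Compound list**
1 | 2,4-dimethoxybenzaldehyde | COc1ccc(C=O)c(OC)c1 | starting material
2 | 2,4-dimethoxyphenyl formate | COc1ccc(OC=O)c(OC)c1 | intermediate
3 | 2,4-dimethoxyphenol | COc1ccc(O)c(OC)c1 | intermediate
4 | 2-(hydroxymethyl)-4,6-dimethoxyphenol (present as its chloromagnesium salt, drawn neutral) | COc1cc(CO)c(O)c(OC)c1 | intermediate
5 | 2-hydroxy-3,5-dimethoxybenzaldehyde | COc1cc(C=O)c(O)c(OC)c1 | intermediate
6 | 2-(benzyloxy)-3,5-dimethoxybenzaldehyde | COc1cc(C=O)c(OCc2ccccc2)c(OC)c1 | intermediate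
7 | 1-bromoicosane | CCCCCCCCCCCCCCCCCCCCBr | starting material
8 | N-methoxy-N-methylacetamide | CC(=O)N(C)OC | starting material
9 | icosylmagnesium bromide | CCCCCCCCCCCCCCCCCCCC[Mg]Br | intermediate
10 | bromomagnesium 2-[methoxy(methyl)amino]docosan-2-olate (chelated tetrahedral adduct, racemic) | CCCCCCCCCCCCCCCCCCCCC(C)(O[Mg]Br)N(C)OC | intermediate
11 | docosan-2-one | CCCCCCCCCCCCCCCCCCCCC(C)=O | intermediate
12 | 1-[2-(benzyloxy)-3,5-dimethoxyphenyl]-1-hydroxytricosan-3-one (racemic) | CCCCCCCCCCCCCCCCCCCCC(=O)CC(O)c1cc(OC)cc(OC)c1OCc1ccccc1 | intermediate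
13 | (E)-1-[2-(benzyloxy)-3,5-dimethoxyphenyl]tricos-1-en-3-one | CCCCCCCCCCCCCCCCCCCCC(=O)/C=C/c1cc(OC)cc(OC)c1OCc1ccccc1 | intermediate
14 | N'-{(1E)-1-[2-(benzyloxy)-3,5-dimethoxyphenyl]tricos-1-en-3-ylidene}-4-methylbenzenesulfonohydrazide (C=N geometry unassigned) | CCCCCCCCCCCCCCCCCCCCC(=NNS(=O)(=O)c1ccc(C)cc1)/C=C/c1cc(OC)cc(OC)c1OCc1ccccc1 | intermediate
15 | N'-(1,3,2-benzodioxaborol-2-yl)-N'-{(1E)-1-[2-(benzyloxy)-3,5-dimethoxyphenyl]tricos-1-en-3-yl}-4-methylbenzenesulfonohydrazide (racemic) | CCCCCCCCCCCCCCCCCCCCC(/C=C/c1cc(OC)cc(OC)c1OCc1ccccc1)N(B1Oc2ccccc2O1)NS(=O)(=O)c1ccc(C)cc1 | intermediate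
16 | {(1E)-1-[2-(benzyloxy)-3,5-dimethoxyphenyl]tricos-1-en-3-yl}diazene (racemic) | CCCCCCCCCCCCCCCCCCCCC(/C=C/c1cc(OC)cc(OC)c1OCc1ccccc1)N=N | intermediate
17 | 2-(benzyloxy)-1,5-dimethoxy-3-[(2E)-tricos-2-en-1-yl]benzene | CCCCCCCCCCCCCCCCCCCC/C=C/Cc1cc(OC)cc(OC)c1OCc1ccccc1 | intermediate
18 | 2,4-dimethoxy-6-tricosylphenol (achiral) | CCCCCCCCCCCCCCCCCCCCCCCc1cc(OC)cc(OC)c1O | target

**Totals**
Total step count: 8.
Longest linear sequence: 7 (steps 1, 2, 3, 5, 6, 7, 8, starting from 1).

**Three steps most likely to fail**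

Step 2 (ortho-formylation). The neighbouring methoxy group can tie up magnesium, and C6 is activated only by the phenoxide, so conversion may stall or methoxymethyl and diarylmethane by-products may appear.
- The fallback sets out from 3 and comes back to the route at 6. It installs the ortho carbon by a sigmatropic shift instead of an aromatic substitution.
- Compound 3 is O-allylated (allyl bromide, K2CO3, acetone, reflux) to 1-(allyloxy)-2,4-dimethoxybenzene F1.
- Aromatic Claisen rearrangement (N,N-diethylaniline, 200 °C) can end only at the one free ortho carbon and gives 2-allyl-4,6-dimethoxyphenol F2.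
- Benzylation (BnBr, K2CO3, DMF) gives 1-allyl-2-(benzyloxy)-3,5-dimethoxybenzene F3.
- KOtBu in DMSO moves the alkene into conjugation to give 2-(benzyloxy)-1,5-dimethoxy-3-[(E)-prop-1-en-1-yl]benzene F4.
- Lemieux–Johnson cleavage (OsO4 cat., NaIO4, 2,6-lutidine, dioxane/H2O) then delivers 6.

Step 5 (aldol condensation). The waxy ketone, the hindered electron-rich aldehyde and the equilibrating base may give slow conversion, some internal-side condensation, or Michael addition of the enolate of 11 to 13.
- The fallback sets out from 11 (partner 6 unchanged) and comes back at 13. It replaces the equilibrium condensation by an irreversible directed aldol followed by a separate elimination.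
- Compound 11 is converted under kinetic control (LiN(iPr)2 with Me3SiCl present, THF, −78 °C) into 2-(trimethylsilyloxy)docos-1-ene F5.
- Mukaiyama aldol addition of F5 to 6 (BF3·OEt2, CH2Cl2, −78 → −40 °C, acidic work-up) gives the aldol 12, which is now isolated.
- Mesylation (MsCl, Et3N, CH2Cl2, 0 °C) gives 1-[2-(benzyloxy)-3,5-dimethoxyphenyl]-3-oxotricosan-1-yl methanesulfonate F6, which DBU eliminates to 13.

Step 7 (reductive transposition, together with its precursor step 6). Pyrazoline formation from 14, incomplete C=N reduction or diazene side reactions would cost material.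
- The fallback sets out from 13 and comes back at 17. It removes the oxygen as an allylic leaving group instead of through a hydrazone.
- Luche reduction (NaBH4, CeCl3·7H2O, MeOH/THF, 0 °C) gives racemic (E)-1-[2-(benzyloxy)-3,5-dimethoxyphenyl]tricos-1-en-3-ol F7.
- Acetylation (Ac2O, pyridine, DMAP) gives (E)-1-[2-(benzyloxy)-3,5-dimethoxyphenyl]tricos-1-en-3-yl acetate F8.
- Formate hydrogenolysis (Pd(PPh3)4 cat., HCO2NH4, dioxane, reflux) proceeds through a π-allyl complex of divalent palladium and gives 17.
- Compound 17 is accompanied by its regioisomer 2-(benzyloxy)-1,5-dimethoxy-3-[(E)-tricos-1-en-1-yl]benzene F9 and by some elimination product 2-(benzyloxy)-1,5-dimethoxy-3-[(1E,3E)-tricosa-1,3-dien-1-yl]benzene F10.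
- Step 8 converts all three into the same 18, so no separation is needed.

**Further compounds**
F1 | step 2 | 1-(allyloxy)-2,4-dimethoxybenzene | C=CCOc1ccc(OC)cc1OC
F2 | step 2 | 2-allyl-4,6-dimethoxyphenol | C=CCc1cc(OC)cc(OC)c1O
F3 | step 2 | 1-allyl-2-(benzyloxy)-3,5-dimethoxybenzene | C=CCc1cc(OC)cc(OC)c1OCc1ccccc1
F4 | step 2 | 2-(benzyloxy)-1,5-dimethoxy-3-[(E)-prop-1-en-1-yl]benzene | C/C=C/c1cc(OC)cc(OC)c1OCc1ccccc1
F5 | step 5 | 2-(trimethylsilyloxy)docos-1-ene | CCCCCCCCCCCCCCCCCCCCC(=C)O[Si](C)(C)C
F6 | step 5 | 1-[2-(benzyloxy)-3,5-dimethoxyphenyl]-3-oxotricosan-1-yl methanesulfonate (racemic) | CCCCCCCCCCCCCCCCCCCCC(=O)CC(OS(C)(=O)=O)c1cc(OC)cc(OC)c1OCc1ccccc1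
F7 | step 7 | (E)-1-[2-(benzyloxy)-3,5-dimethoxyphenyl]tricos-1-en-3-ol (racemic) | CCCCCCCCCCCCCCCCCCCCC(O)/C=C/c1cc(OC)cc(OC)c1OCc1ccccc1
F8 | step 7 | (E)-1-[2-(benzyloxy)-3,5-dimethoxyphenyl]tricos-1-en-3-yl acetate (racemic) | CCCCCCCCCCCCCCCCCCCCC(OC(C)=O)/C=C/c1cc(OC)cc(OC)c1OCc1ccccc1
F9 | step 7 | 2-(benzyloxy)-1,5-dimethoxy-3-[(E)-tricos-1-en-1-yl]benzene | CCCCCCCCCCCCCCCCCCCCC/C=C/c1cc(OC)cc(OC)c1OCc1ccccc1
F10 | step 7 | 2-(benzyloxy)-1,5-dimethoxy-3-[(1E,3E)-tricosa-1,3-dien-1-yl]benzene | CCCCCCCCCCCCCCCCCCC/C=C/C=C/c1cc(OC)cc(OC)c1OCc1ccccc1
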